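**Plan**

1. Decahydroquinoline numbering is used throughout (N1, C2–C4, C4a, C5–C8, C8a; side chain C1'–C8'). The retrosynthesis cuts the C3–O acyl bond first, then C4a–C5 and C8–C8a together, then N1–C8a and C4–C4a in the heterocycle and C6–C7 and C3'–C4' in the diene.
2. Enabling feature: with a carbonyl placed at C4, the ring-fusion atoms C4a and C8a are the alkene of an N-acyl 2,3-dihydropyridin-4-one. C5–C8 with the chain on C5 are an (E)-1-alkylbuta-1,3-diene, so the carbocycle is the ring a Diels–Alder reaction closes onto the finished heterocycle.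
3. Forward order: piperidinone ring (steps 1–6), diene chain (steps 7–10), cyclohexene ring by cycloaddition (step 11). Then the C4 oxygen is removed, C6=C7 is saturated with release of the C3 hydroxyl, and the octenoate is attached before deprotection (steps 12–17).
4. Stereochemistry: C2 and C3 come from a ligand-controlled syn aminohydroxylation of methyl crotonate, and C5' from (R)-2-propyloxirane. C4a, C5 and C8a come from an endo cycloaddition on the face opposite the pseudoaxial C2 methyl group; the enoate geometry comes from the purchased acid.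
5. The C3 oxygen is carried as a benzyl ether: it survives the acidic ring closure, can chelate the Lewis acid next to the C4 carbonyl, and leaves in the same hydrogenation that saturates C6=C7.

Key step: step 11

Assumption: the configuration at C4 of alcohol 18 and xanthate 19 is not controlled and not needed (C4 becomes CH2 in step 14), so both epimers are carried on and C4 is left undefined in their SMILES.

**Route**

Step 1
Reactants: 1 methyl (E)-but-2-enoate
Product: 2 methyl (2S,3R)-3-[(tert-butoxycarbonyl)amino]-2-hydroxybutanoate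
Conditions: BocNH2, t-BuOCl, NaOH, K2OsO2(OH)4 (4 mol %), (DHQD)2PHAL (5 mol %), n-PrOH/H2O 1:1, 0 °C → rt
Reagents that add atoms: tert-butyl carbamate NC(=O)OC(C)(C)C; water O
Why: Sharpless asymmetric aminohydroxylation (carbamate variant) adds N and O syn across the E-alkene with N at the β-carbon, and the (DHQD)2PHAL ligand should select the face that gives the 2S,3R isomer, so both stereocentres of the heterocycle (later C3 and C2 of the quinoline) are set here.

Step 2
Reactants: 2 methyl (2S,3R)-3-[(tert-butoxycarbonyl)amino]-2-hydroxybutanoate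
Product: 3 methyl (2S,3R)-2-(benzyloxy)-3-[(tert-butoxycarbonyl)amino]butanoate
Conditions: 2-benzyloxy-1-methylpyridinium triflate (2 equiv), MgO (2 equiv), PhCF3, 85 °C
Reagents that add atoms: 2-benzyloxy-1-methylpyridinium triflate C[n+]1ccccc1OCc1ccccc1.[O-]S(=O)(=O)C(F)(F)F
Why: Neutral SN1-type O-benzylation by benzyl transfer from the pyridinium salt avoids the basic conditions under which the alkoxide could attack the Boc group or epimerise C2, and installs an ether that survives HCl, can chelate a Lewis acid and leaves later by hydrogenolysis.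

Step 3
Reactants: 3 methyl (2S,3R)-2-(benzyloxy)-3-[(tert-butoxycarbonyl)amino]butanoate
Product: 4 tert-butyl N-[(2R,3S)-3-(benzyloxy)-4-[methoxy(methyl)amino]-4-oxobutan-2-yl]carbamate
Conditions: MeNH(OMe)·HCl (1.6 equiv), i-PrMgCl (4.5 equiv), THF, −20 → 0 °C
Reagents that add atoms: N,O-dimethylhydroxylamine hydrochloride CNOC.Cl
Why: Weinreb amide formation by attack of the in situ magnesium amide on the methyl ester at low temperature, conditions known to leave α-alkoxy stereocentres intact.

Step 4
Reactants: 4 tert-butyl N-[(2R,3S)-3-(benzyloxy)-4-[methoxy(methyl)amino]-4-oxobutan-2-yl]carbamate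
Product: 5 tert-butyl N-[(2R,3S)-3-(benzyloxy)-4-oxohex-5-yn-2-yl]carbamate
Conditions: HC≡CMgBr (4 equiv), THF, 0 °C → rt; cold aq. NaHSO4 quench
Reagents that add atoms: ethynylmagnesium bromide C#C[Mg]Br
Why: Weinreb ketone synthesis, in which the chelated tetrahedral magnesium adduct stops at the ketone stage (this forms C4–C4a), and the cold acidic quench keeps the released N,O-dimethylhydroxylamine from adding to the ynone.

Step 5
Reactants: 5 tert-butyl N-[(2R,3S)-3-(benzyloxy)-4-oxohex-5-yn-2-yl]carbamate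
Product: 7 (2R,3S)-3-(benzyloxy)-2-methyl-2,3-dihydropyridin-4(1H)-one, via chlorovinyl ketone hydrochloride 6 (not isolated)
Conditions: 4 M HCl in dioxane, 0 °C → rt; evaporate; K2CO3, MeOH, rt
Reagents that add atoms: none
Why: Acid removes the Boc group and hydrochlorinates the ynone to the β-chlorovinyl ketone, and on basification the free amine closes N1–C8a by conjugate addition–elimination (net 6-endo aza-Michael cyclisation), a sequence that avoids a free amino ynone and should leave C2 and C3 untouched.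

Step 6
Reactants: 7 (2R,3S)-3-(benzyloxy)-2-methyl-2,3-dihydropyridin-4(1H)-one
Product: 8 tert-butyl (2R,3S)-3-(benzyloxy)-2-methyl-4-oxo-3,4-dihydropyridine-1(2H)-carboxylate
Conditions: Boc2O (1.5 equiv), DMAP (0.1 equiv), Et3N, MeCN, rt
Reagents that add atoms: di-tert-butyl dicarbonate CC(C)(C)OC(=O)OC(=O)OC(C)(C)C
Why: DMAP-catalysed N-acylation of the vinylogous amide N–H gives a vinylogous imide, which makes the future C4a=C8a alkene electron-poor and, through A1,3 strain with the carbamate, pushes the C2 methyl group pseudoaxial.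

Step 7
Reactants: 9 (5-chloropent-1-yn-1-yl)trimethylsilane; 10 (R)-2-propyloxirane
Product: 12 (R)-10-(trimethylsilyl)dec-9-yn-4-ol, via Grignard reagent 11 (not isolated)
Conditions: Mg, THF, reflux; then CuI (10 mol %), 10, THF, −30 → 0 °C; aq. NH4Cl
Reagents that add atoms: none
Why: Copper-catalysed Grignard opening of a terminal epoxide (SN2 at the CH2 carbon) forms the C3'–C4' bond without touching the carbinol stereocentre, the C-silyl group masking the acidic alkyne hydrogen during Grignard formation.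

Step 8
Reactants: 12 (R)-10-(trimethylsilyl)dec-9-yn-4-ol
Product: 13 (R)-dec-9-yn-4-ol
Conditions: K2CO3 (cat.), MeOH, rt
Reagents that add atoms: none
Why: Base-catalysed methanolysis of the alkynyl C–Si bond (protodesilylation) is selective for the alkynylsilane.

Step 9
Reactants: 13 (R)-dec-9-yn-4-ol
Product: 14 (R)-tert-butyl(dec-9-yn-4-yloxy)dimethylsilane
Conditions: TBSCl, imidazole, DMF, rt
Reagents that add atoms: tert-butyldimethylsilyl chloride CC(C)(C)[Si](C)(C)Cl
Why: Standard silylation gives an ether that should tolerate hydrozirconation, the Lewis acid, hydride, radical and hydrogenation steps and fall only in the final acid treatment.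

Step 10
Reactants: 14 (R)-tert-butyl(dec-9-yn-4-yloxy)dimethylsilane
Product: 16 (R,E)-tert-butyl(dodeca-9,11-dien-4-yloxy)dimethylsilane, via alkenylzirconocene chloride 15 (not isolated)
Conditions: Cp2Zr(H)Cl (1.3 equiv), THF, rt; then vinyl bromide (2 equiv), Pd(PPh3)4 (5 mol %), ZnCl2 (20 mol %), rt
Reagents that add atoms: vinyl bromide C=CBr
Why: syn-Hydrozirconation places zirconium at the terminal carbon to give the (E)-alkenylzirconocene, and Pd-catalysed Negishi-type cross-coupling with vinyl bromide proceeds with retention, so the (E)-1-alkylbutadiene should form as a single geometric isomer.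

Step 11
Reactants: 8 tert-butyl (2R,3S)-3-(benzyloxy)-2-methyl-4-oxo-3,4-dihydropyridine-1(2H)-carboxylate; 16 (R,E)-tert-butyl(dodeca-9,11-dien-4-yloxy)dimethylsilane
Product: 17 tert-butyl (2R,3S,4aS,5S,8aR)-3-(benzyloxy)-5-[(5R)-5-[(tert-butyldimethylsilyl)oxy]octyl]-2-methyl-4-oxo-3,4,4a,5,8,8a-hexahydroquinoline-1(2H)-carboxylate
Conditions: Me2AlCl (2.2 equiv), 16 (3 equiv), CH2Cl2, −78 → −20 °C; cold aq. Rochelle-salt quench
Reagents that add atoms: none
Why: This is a concerted but asynchronous, Lewis-acid-accelerated normal-demand Diels–Alder reaction in which Me2AlCl, held in a five-membered chelate between the C4 carbonyl and the C3 benzyloxy oxygen, lowers the LUMO of the vinylogous imide; the closest known reaction type is the aluminium-halide-promoted cycloaddition of cyclohex-2-enones and N-acyl-2,3-dihydropyridin-4-ones with 1-substituted butadienes to give cis-fused bicyclic ketones. The cyclohexene ring (C4a, C5, C6, C7, C8, C8a) is closed as a [4+2] annulation by suprafacial bonding of both diene termini to one face of the C4a=C8a alkene, with C8–C8a (unsubstituted diene terminus to the β-carbon next to nitrogen) running ahead of C4a–C5, which fixes the ortho regiochemistry with the side chain next to C4a. The cis relationship of C4a and C8a follows from suprafacial addition, and their absolute sense from attack on the face opposite the C2 methyl group, which A1,3 strain with the carbamate holds pseudoaxial over one face of C8a (the cis C3 benzyloxy group lies on that same face). C5 is set by the (E)-geometry of the diene together with the endo transition state (diene π-system under the C4 carbonyl), which places H5 cis to H4a. The step therefore needs regio-, endo- and π-facial selectivity, secured in turn by the polarised enaminone/1-alkyldiene pairing, by the Lewis-acid-enhanced endo preference and by the pseudoaxial C2 methyl group. Excess diene, low temperature and a cold quench are planned to outrun diene oligomerisation, carbamate cleavage and epimerisation at C4a.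

Step 12
Reactants: 17 tert-butyl (2R,3S,4aS,5S,8aR)-3-(benzyloxy)-5-[(5R)-5-[(tert-butyldimethylsilyl)oxy]octyl]-2-methyl-4-oxo-3,4,4a,5,8,8a-hexahydroquinoline-1(2H)-carboxylate
Product: 18 tert-butyl (2R,3S,4RS,4aS,5S,8aR)-3-(benzyloxy)-5-[(5R)-5-[(tert-butyldimethylsilyl)oxy]octyl]-4-hydroxy-2-methyl-3,4,4a,5,8,8a-hexahydroquinoline-1(2H)-carboxylate
Conditions: NaBH4, CeCl3·7H2O, MeOH, −40 °C
Reagents that add atoms: none
Why: Luche reduction (1,2-hydride delivery under near-neutral cerium buffering) should convert the C4 ketone into the alcohol fast enough to forestall base-induced epimerisation at C4a, and the new C4 configuration is irrelevant.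

Step 13
Reactants: 18 tert-butyl (2R,3S,4RS,4aS,5S,8aR)-3-(benzyloxy)-5-[(5R)-5-[(tert-butyldimethylsilyl)oxy]octyl]-4-hydroxy-2-methyl-3,4,4a,5,8,8a-hexahydroquinoline-1(2H)-carboxylate
Product: 19 tert-butyl (2R,3S,4RS,4aS,5S,8aR)-3-(benzyloxy)-5-[(5R)-5-[(tert-butyldimethylsilyl)oxy]octyl]-2-methyl-4-{[(methylsulfanyl)carbonothioyl]oxy}-3,4,4a,5,8,8a-hexahydroquinoline-1(2H)-carboxylate
Conditions: NaH, CS2, THF, 0 °C → rt; then MeI
Reagents that add atoms: carbon disulfide S=C=S; iodomethane CI
Why: Xanthate formation (alkoxide addition to CS2, then S-methylation) prepares the C4 oxygen for radical C–O cleavage, and no base-sensitive stereocentre remains once the ketone is gone.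

Step 14
Reactants: 19 tert-butyl (2R,3S,4RS,4aS,5S,8aR)-3-(benzyloxy)-5-[(5R)-5-[(tert-butyldimethylsilyl)oxy]octyl]-2-methyl-4-{[(methylsulfanyl)carbonothioyl]oxy}-3,4,4a,5,8,8a-hexahydroquinoline-1(2H)-carboxylate
Product: 20 tert-butyl (2R,3R,4aS,5S,8aR)-3-(benzyloxy)-5-[(5R)-5-[(tert-butyldimethylsilyl)oxy]octyl]-2-methyl-3,4,4a,5,8,8a-hexahydroquinoline-1(2H)-carboxylate
Conditions: Bu3SnH (2 equiv), AIBN (cat.), toluene, 100 °C
Reagents that add atoms: none
Why: Barton–McCombie deoxygenation (stannyl radical addition to the thiocarbonyl, β-scission to the secondary C4 radical, hydrogen transfer from Bu3SnH) gives the CH2 group, the isolated C6=C7 alkene and the ethers being inert to the chain.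

Step 15
Reactants: 20 tert-butyl (2R,3R,4aS,5S,8aR)-3-(benzyloxy)-5-[(5R)-5-[(tert-butyldimethylsilyl)oxy]octyl]-2-methyl-3,4,4a,5,8,8a-hexahydroquinoline-1(2H)-carboxylate
Product: 21 tert-butyl (2R,3R,4aS,5S,8aR)-5-[(5R)-5-[(tert-butyldimethylsilyl)oxy]octyl]-3-hydroxy-2-methyloctahydroquinoline-1(2H)-carboxylate
Conditions: H2 (1 atm), Pd(OH)2/C, EtOAc, rt
Reagents that add atoms: none
Why: Heterogeneous catalytic hydrogenation saturates the disubstituted C6=C7 alkene (no new stereocentre) and hydrogenolyses the benzyl ether in the same operation, while the carbamate and the TBS ether are stable in EtOAc.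

Step 16
Reactants: 21 tert-butyl (2R,3R,4aS,5S,8aR)-5-[(5R)-5-[(tert-butyldimethylsilyl)oxy]octyl]-3-hydroxy-2-methyloctahydroquinoline-1(2H)-carboxylate; 22 (E)-oct-2-enoic acid
Product: 23 tert-butyl (2R,3R,4aS,5S,8aR)-5-[(5R)-5-[(tert-butyldimethylsilyl)oxy]octyl]-2-methyl-3-{[(2E)-oct-2-enoyl]oxy}octahydroquinoline-1(2H)-carboxylate
Conditions: 22 (2 equiv), EDC·HCl (2.5 equiv), DMAP (0.5 equiv), CH2Cl2, 0 °C → rt
Reagents that add atoms: none
Why: Steglich esterification (carbodiimide activation, DMAP acyl transfer) acylates the only free hydroxyl, the carbamate keeping nitrogen out of the reaction and the (E)-enoate geometry coming from the acid.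

Step 17
Reactants: 23 tert-butyl (2R,3R,4aS,5S,8aR)-5-[(5R)-5-[(tert-butyldimethylsilyl)oxy]octyl]-2-methyl-3-{[(2E)-oct-2-enoyl]oxy}octahydroquinoline-1(2H)-carboxylate
Product: 24 (2R,3R,4aS,5S,8aR)-5-[(5R)-5-hydroxyoctyl]-2-methyldecahydroquinolin-3-yl (2E)-oct-2-enoate
Conditions: TFA/H2O 9:1, 0 °C → rt; then aq. NaHCO3
Reagents that add atoms: none
Why: Acidolysis with aqueous TFA cleaves the Boc carbamate (loss of the tert-butyl cation, decarboxylation) and hydrolyses the secondary TBS ether in one operation under conditions that should leave the conjugated ester intact, and the basic work-up releases the free amine.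

**Compound list**

1 | methyl (E)-but-2-enoate (methyl crotonate) | C/C=C/C(=O)OC | starting material
2 | methyl (2S,3R)-3-[(tert-butoxycarbonyl)amino]-2-hydroxybutanoate | C[C@@H](NC(=O)OC(C)(C)C)[C@H](O)C(=O)OC | intermediate
3 | methyl (2S,3R)-2-(benzyloxy)-3-[(tert-butoxycarbonyl)amino]butanoate | C[C@@H](NC(=O)OC(C)(C)C)[C@H](OCc1ccccc1)C(=O)OC | intermediate
4 | tert-butyl N-[(2R,3S)-3-(benzyloxy)-4-[methoxy(methyl)amino]-4-oxobutan-2-yl]carbamate | C[C@@H](NC(=O)OC(C)(C)C)[C@H](OCc1ccccc1)C(=O)N(C)OC | intermediate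
5 | tert-butyl N-[(2R,3S)-3-(benzyloxy)-4-oxohex-5-yn-2-yl]carbamate | C[C@@H](NC(=O)OC(C)(C)C)[C@H](OCc1ccccc1)C(=O)C#C | intermediate
6 | (1Z,4S,5R)-5-amino-4-(benzyloxy)-1-chlorohex-1-en-3-one hydrochloride (Z expected from anti addition of HCl; either geometry would cyclise) | C[C@@H](N)[C@H](OCc1ccccc1)C(=O)/C=C\Cl.Cl | intermediate (not isolated)
7 | (2R,3S)-3-(benzyloxy)-2-methyl-2,3-dihydropyridin-4(1H)-one | c2ccccc2CO[C@@H]1C(=O)C=CN[C@@H]1C | intermediate
8 | tert-butyl (2R,3S)-3-(benzyloxy)-2-methyl-4-oxo-3,4-dihydropyridine-1(2H)-carboxylate (2-methyl and 3-benzyloxy cis) | c2ccccc2CO[C@@H]1C(=O)C=CN(C(=O)OC(C)(C)C)[C@@H]1C | intermediate (dienophile)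
9 | (5-chloropent-1-yn-1-yl)trimethylsilane | C[Si](C)(C)C#CCCCCl | starting material
10 | (R)-2-propyloxirane | CCC[C@@H]1CO1 | starting material
11 | [5-(trimethylsilyl)pent-4-yn-1-yl]magnesium chloride | C[Si](C)(C)C#CCCC[Mg]Cl | intermediate (not isolated)
12 | (R)-10-(trimethylsilyl)dec-9-yn-4-ol | CCC[C@@H](O)CCCCC#C[Si](C)(C)C | intermediate
13 | (R)-dec-9-yn-4-ol | CCC[C@@H](O)CCCCC#C | intermediate
14 | (R)-tert-butyl(dec-9-yn-4-yloxy)dimethylsilane | CCC[C@@H](O[Si](C)(C)C(C)(C)C)CCCCC#C | intermediate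
15 | chlorobis(cyclopentadienyl)[(1E,7R)-7-[(tert-butyldimethylsilyl)oxy]dec-1-en-1-yl]zirconium | CCC[C@@H](O[Si](C)(C)C(C)(C)C)CCCC/C=C/[Zr](Cl)(C1C=CC=C1)C1C=CC=C1 | intermediate (not isolated)
16 | (R,E)-tert-butyl(dodeca-9,11-dien-4-yloxy)dimethylsilane | CCC[C@@H](O[Si](C)(C)C(C)(C)C)CCCC/C=C/C=C | intermediate (diene)
17 | tert-butyl (2R,3S,4aS,5S,8aR)-3-(benzyloxy)-5-[(5R)-5-[(tert-butyldimethylsilyl)oxy]octyl]-2-methyl-4-oxo-3,4,4a,5,8,8a-hexahydroquinoline-1(2H)-carboxylate (cis ring fusion; H4a, H5, H8a all cis and on the face of the C2 methyl and C3 oxygen) | c3ccccc3CO[C@@H]1C(=O)[C@H]2[C@@H](CCCC[C@H](O[Si](C)(C)C(C)(C)C)CCC)C=CC[C@H]2N(C(=O)OC(C)(C)C)[C@@H]1C | intermediate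
18 | tert-butyl (2R,3S,4RS,4aS,5S,8aR)-3-(benzyloxy)-5-[(5R)-5-[(tert-butyldimethylsilyl)oxy]octyl]-4-hydroxy-2-methyl-3,4,4a,5,8,8a-hexahydroquinoline-1(2H)-carboxylate (C4 epimers) | c3ccccc3CO[C@@H]1C(O)[C@H]2[C@@H](CCCC[C@H](O[Si](C)(C)C(C)(C)C)CCC)C=CC[C@H]2N(C(=O)OC(C)(C)C)[C@@H]1C | intermediate
19 | tert-butyl (2R,3S,4RS,4aS,5S,8aR)-3-(benzyloxy)-5-[(5R)-5-[(tert-butyldimethylsilyl)oxy]octyl]-2-methyl-4-{[(methylsulfanyl)carbonothioyl]oxy}-3,4,4a,5,8,8a-hexahydroquinoline-1(2H)-carboxylate (C4 epimers) | c3ccccc3CO[C@@H]1C(OC(=S)SC)[C@H]2[C@@H](CCCC[C@H](O[Si](C)(C)C(C)(C)C)CCC)C=CC[C@H]2N(C(=O)OC(C)(C)C)[C@@H]1C | intermediate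
20 | tert-butyl (2R,3R,4aS,5S,8aR)-3-(benzyloxy)-5-[(5R)-5-[(tert-butyldimethylsilyl)oxy]octyl]-2-methyl-3,4,4a,5,8,8a-hexahydroquinoline-1(2H)-carboxylate | c3ccccc3CO[C@@H]1C[C@H]2[C@@H](CCCC[C@H](O[Si](C)(C)C(C)(C)C)CCC)C=CC[C@H]2N(C(=O)OC(C)(C)C)[C@@H]1C | intermediate
21 | tert-butyl (2R,3R,4aS,5S,8aR)-5-[(5R)-5-[(tert-butyldimethylsilyl)oxy]octyl]-3-hydroxy-2-methyloctahydroquinoline-1(2H)-carboxylate | O[C@@H]1C[C@H]2[C@@H](CCCC[C@H](O[Si](C)(C)C(C)(C)C)CCC)CCC[C@H]2N(C(=O)OC(C)(C)C)[C@@H]1C | intermediate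
22 | (E)-oct-2-enoic acid | CCCCC/C=C/C(=O)O | starting material
23 | tert-butyl (2R,3R,4aS,5S,8aR)-5-[(5R)-5-[(tert-butyldimethylsilyl)oxy]octyl]-2-methyl-3-{[(2E)-oct-2-enoyl]oxy}octahydroquinoline-1(2H)-carboxylate | CCCCC/C=C/C(=O)O[C@@H]1C[C@H]2[C@@H](CCCC[C@H](O[Si](C)(C)C(C)(C)C)CCC)CCC[C@H]2N(C(=O)OC(C)(C)C)[C@@H]1C | intermediate
24 | (2R,3R,4aS,5S,8aR)-5-[(5R)-5-hydroxyoctyl]-2-methyldecahydroquinolin-3-yl (2E)-oct-2-enoate | CCCCC/C=C/C(=O)O[C@@H]1C[C@H]2[C@@H](CCCC[C@H](O)CCC)CCC[C@H]2N[C@@H]1C | target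

**Step count**

Total: 17 steps. Longest linear sequence: 13 steps (steps 1–6, then 11–17); the diene branch is 4 steps (7–10).

**Steps most likely to fail**

1. Step 11. The vinylogous imide may add an unactivated alkyl diene too slowly, so that Lewis-acid cleavage of the carbamate, oligomerisation of the diene, epimerisation at C4a or leakage to the methyl-side face compete. The fallback keeps the same two bonds but adds a removable activating group, and sets out from 8. Electrophilic bromination at the enamide β-carbon (NBS, CH2Cl2, 0 °C → rt) should give tert-butyl (2R,3S)-3-(benzyloxy)-5-bromo-2-methyl-4-oxo-3,4-dihydropyridine-1(2H)-carboxylate F1. α-Bromo enones are considerably better dienophiles than the parent enones, so F1 should add diene 16 under milder promotion (Me2AlCl at −78 °C, or simply in warm toluene) with the same regio-, endo- and facial sense. This gives tert-butyl (2R,3S,4aR,5S,8aR)-3-(benzyloxy)-4a-bromo-5-[(5R)-5-[(tert-butyldimethylsilyl)oxy]octyl]-2-methyl-4-oxo-3,4,4a,5,8,8a-hexahydroquinoline-1(2H)-carboxylate F2. Radical debromination (Bu3SnH, AIBN, benzene, 80 °C) then replaces bromine by hydrogen. Hydrogen transfer to the C4a radical is expected on the face away from the C5 side chain, which restores the cis ring fusion, and the route is rejoined at 17.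

2. Step 13. The C4 alkoxide is flanked by the C3 benzyloxy group and the ring fusion, so thiocarbonylation may stay incomplete and the radical deoxygenation that follows may be sluggish. The fallback removes the oxygen through sulfur and sets out from 17. Dithioketalisation (ethane-1,2-dithiol, Zn(OTf)2, CH2Cl2, rt) should give the C4 spiro-1,3-dithiolane of 17, tert-butyl (2R,3S,4aS,5S,8aR)-3-(benzyloxy)-5-[(5R)-5-[(tert-butyldimethylsilyl)oxy]octyl]-4,4-(ethane-1,2-diyldisulfanediyl)-2-methyl-3,4,4a,5,8,8a-hexahydroquinoline-1(2H)-carboxylate F3. Raney nickel in refluxing ethanol should then cleave both C–S bonds, saturate C6=C7 and hydrogenolyse the benzyl ether (any remaining benzyl ether would be finished with H2, Pd(OH)2/C). The route is rejoined at 21, so steps 12–15 are bypassed.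

3. Step 5. Basification of the chlorovinyl ketone may epimerise the α-benzyloxy carbon or eliminate the β-amino group before the ring closes. The fallback closes the same N1–C8a bond by amine exchange on an enaminone and sets out from 4. Methylmagnesium bromide (THF, 0 °C) should give tert-butyl N-[(2R,3S)-3-(benzyloxy)-4-oxopentan-2-yl]carbamate F4. Condensation at the methyl group with N,N-dimethylformamide dimethyl acetal (toluene, 90 °C) should give tert-butyl N-[(2R,3S,5E)-3-(benzyloxy)-6-(dimethylamino)-4-oxohex-5-en-2-yl]carbamate F5. Boc removal (TFA, CH2Cl2) followed by warming with Et3N in MeOH lets the primary amine displace dimethylamine by addition–elimination, and the route is rejoined at 7.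

**Further compounds**

F1 | step 11 | tert-butyl (2R,3S)-3-(benzyloxy)-5-bromo-2-methyl-4-oxo-3,4-dihydropyridine-1(2H)-carboxylate | c2ccccc2CO[C@@H]1C(=O)C(Br)=CN(C(=O)OC(C)(C)C)[C@@H]1C
F2 | step 11 | tert-butyl (2R,3S,4aR,5S,8aR)-3-(benzyloxy)-4a-bromo-5-[(5R)-5-[(tert-butyldimethylsilyl)oxy]octyl]-2-methyl-4-oxo-3,4,4a,5,8,8a-hexahydroquinoline-1(2H)-carboxylate | c3ccccc3CO[C@@H]1C(=O)[C@@]2(Br)[C@@H](CCCC[C@H](O[Si](C)(C)C(C)(C)C)CCC)C=CC[C@H]2N(C(=O)OC(C)(C)C)[C@@H]1C
F3 | step 13 | tert-butyl (2R,3S,4aS,5S,8aR)-3-(benzyloxy)-5-[(5R)-5-[(tert-butyldimethylsilyl)oxy]octyl]-4,4-(ethane-1,2-diyldisulfanediyl)-2-methyl-3,4,4a,5,8,8a-hexahydroquinoline-1(2H)-carboxylate | c3ccccc3CO[C@@H]1C4(SCCS4)[C@H]2[C@@H](CCCC[C@H](O[Si](C)(C)C(C)(C)C)CCC)C=CC[C@H]2N(C(=O)OC(C)(C)C)[C@@H]1C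
F4 | step 5 | tert-butyl N-[(2R,3S)-3-(benzyloxy)-4-oxopentan-2-yl]carbamate | C[C@@H](NC(=O)OC(C)(C)C)[C@H](OCc1ccccc1)C(C)=O
F5 | step 5 | tert-butyl N-[(2R,3S,5E)-3-(benzyloxy)-6-(dimethylamino)-4-oxohex-5-en-2-yl]carbamate | C[C@@H](NC(=O)OC(C)(C)C)[C@H](OCc1ccccc1)C(=O)/C=C/N(C)C
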